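The furan ring is opened at its aryl C–O bond: the ether oxygen links the spiro carbon (isoindolinone C3) to naphthalene C8, the peri neighbour of C1, which carries the spiro carbon. Because naphthalene C2 is oxygenated and isoindolinone C4 is methoxylated, a metal bound to the C3 hydroxyl finds a single aromatic C–H in range, the peri C8–H. One palladium-catalysed, ligand-controlled C–H etherification of a racemic, ring–chain-equilibrating 3-hydroxy-3-(1-naphthyl)isoindolinone therefore closes the naphtho[1,8-bc]furan ring and fixes the spiro stereocentre by dynamic kinetic resolution. The precursor carries the naphthol as a triisopropylsilyl ether and the hydroxyethyl arm as a tert-butyldimethylsilyl ether.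

Key step: step 6

Remarks on the chemistry (one line each)
- Locants: with the lactam carbonyl as C1 and the carbinol carbon as C3, the methoxy group of the hydroxylactam is at C4 (next to C3a), not C7; only this pattern maps onto the target, and it is the one that lithiation between amide and methoxy delivers (in spiro numbering of the target the same carbon is C7).
- Descriptor: the spiro carbon of the target is S; the same spatial arrangement in bis-silyl ether 12 is named R, because O–Si on the naphthalene branch then outranks O–CH3 on the anisole branch.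
- Assumption: the sense of induction of the amino-acid ligand in step 6 cannot be predicted; the step is written with whichever of the two equally available antipodes of Boc-tert-leucine delivers (R)-12.
- Design: the naphthalene enters as a C1 aldehyde made by direct formylation, so no aryllithium is ever generated next to a silyl ether (silyl shift from O to C), and the naphthol carries the slow-migrating triisopropylsilyl group because it sits beside an alkoxide in steps 4 and 6.

Step 1
Reactants: 1 3-methoxybenzoyl chloride; 2 2-[(tert-butyldimethylsilyl)oxy]ethan-1-amine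
Product: 3 N-{2-[(tert-butyldimethylsilyl)oxy]ethyl}-3-methoxybenzamide
Conditions: Et3N, CH2Cl2, 0 °C to rt
Reagents that add atoms: none
Why: N-Acylation of a primary amine by an aroyl chloride (Schotten–Baumann-type amide formation) is fast at 0 °C, and Et3N takes up the HCl so that the silyl ether is not touched.

Step 2
Reactants: 4 6-methylnaphthalen-2-ol
Product: 6 2-hydroxy-6-methylnaphthalene-1-carbaldehyde, via 1-(hydroxymethyl)-6-methylnaphthalen-2-ol 5 (not isolated)
Conditions: MgCl2, Et3N, (CH2O)n, MeCN, reflux; then aq. HCl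
Reagents that add atoms: formaldehyde (used as paraformaldehyde), C=O
Why: In the magnesium-mediated ortho-formylation of phenols (Casnati–Skattebøl reaction) the magnesium naphthoxide delivers formaldehyde only to an ortho carbon, of which the α-position C1 is by far the more nucleophilic, and the hydroxymethyl intermediate 5 is oxidised in the flask by hydride transfer to a second formaldehyde.

Step 3
Reactants: 6 2-hydroxy-6-methylnaphthalene-1-carbaldehyde
Product: 7 6-methyl-2-[(triisopropylsilyl)oxy]naphthalene-1-carbaldehyde
Conditions: TIPSCl, imidazole, DMF, rt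
Reagents that add atoms: triisopropylsilyl chloride, CC(C)[Si](Cl)(C(C)C)C(C)C
Why: Imidazole-promoted O-silylation of the naphthol; the triisopropylsilyl group is chosen because it migrates to neighbouring alkoxides far more slowly than smaller silyl groups and still falls to fluoride at the end.

Step 4
Reactants: 3 N-{2-[(tert-butyldimethylsilyl)oxy]ethyl}-3-methoxybenzamide; 7 6-methyl-2-[(triisopropylsilyl)oxy]naphthalene-1-carbaldehyde
Product: 9 (±)-N-{2-[(tert-butyldimethylsilyl)oxy]ethyl}-2-[hydroxy{6-methyl-2-[(triisopropylsilyl)oxy]naphthalen-1-yl}methyl]-3-methoxybenzamide, via N,2-dilithio amide 8 (not isolated)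
Conditions: 3, s-BuLi (2.2 equiv), TMEDA, THF, −78 °C; then 7, −78 °C; aq. NH4Cl at −78 °C
Reagents that add atoms: none
Why: Directed ortho-metalation: after N–H deprotonation the lithium amidate and the methoxy group jointly steer s-BuLi to C2 between them, and the aryllithium adds 1,2 to the non-enolisable aldehyde, giving a racemic carbinol whose stereocentre is erased in step 5.

Step 5
Reactants: 9 (±)-N-{2-[(tert-butyldimethylsilyl)oxy]ethyl}-2-[hydroxy{6-methyl-2-[(triisopropylsilyl)oxy]naphthalen-1-yl}methyl]-3-methoxybenzamide
Product: 11 (±)-2-{2-[(tert-butyldimethylsilyl)oxy]ethyl}-3-hydroxy-4-methoxy-3-{6-methyl-2-[(triisopropylsilyl)oxy]naphthalen-1-yl}isoindolin-1-one, via keto amide 10 (not isolated)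
Conditions: Dess–Martin periodinane, NaHCO3, CH2Cl2, 0 °C to rt
Reagents that add atoms: none
Why: Dess–Martin oxidation of the diaryl carbinol gives keto amide 10, whose secondary amide N–H adds to the neighbouring ketone (ring–chain tautomerism of 2-aroylbenzamides) to form the five-membered hydroxylactam as a racemate.

Step 6
Reactants: 11 (±)-2-{2-[(tert-butyldimethylsilyl)oxy]ethyl}-3-hydroxy-4-methoxy-3-{6-methyl-2-[(triisopropylsilyl)oxy]naphthalen-1-yl}isoindolin-1-one
Product: 12 (R)-2-{2-[(tert-butyldimethylsilyl)oxy]ethyl}-7-methoxy-7'-methyl-3'-[(triisopropylsilyl)oxy]spiro[isoindoline-1,2'-naphtho[1,8-bc]furan]-3-one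
Conditions: Pd(OAc)2 (10 mol %), Boc-tert-leucine (20 mol %) in the antipode that leads to (R)-12, PhI(OAc)2 (1.5 equiv), Li2CO3 (1.5 equiv), C6F6, 80 °C
Reagents that add atoms: none
Why: Proposed new method: Li2CO3 turns the hemiaminal into an alkoxide that binds divalent palladium carrying the mono-protected amino acid; carboxylate-assisted concerted metalation–deprotonation at naphthalene C8–H gives a six-membered oxapalladacycle (Pd, O, C3, naphthalene C1, C8a, C8), PhI(OAc)2 oxidises it to tetravalent palladium, and aryl C–O reductive elimination releases the ether and divalent palladium. The closest known reactions are the hydroxyl-directed palladium-catalysed C–H activation/C–O cyclisation of tertiary alcohols to dihydrobenzofurans with PhI(OAc)2 and the amino-acid-ligand-controlled enantioselective C–H activation/C–O lactonisation to benzofuranones; new here are the peri C–H, the hemiaminal donor and the dynamic resolution. The five-membered furan ring (O, C3, naphthalene C1, C8a, C8) closes by ring-contracting C–O reductive elimination from that palladacycle, so only the aryl C–O bond is made and the C3–O bond of the hemiaminal is carried through intact. The spiro stereocentre is controlled by the chiral ligand: the two hemiaminal enantiomers give diastereomeric C–H cleavage transition states, and the slower-reacting one is fed back through base-mediated ring opening to achiral keto amide 10 and reclosure, so all material can drain through the faster palladacycle, after which the etherified centre has no open-chain tautomer and stays fixed. Site selectivity needs no further control, because naphthalene C2 carries OSi and isoindolinone C4 carries OMe, leaving C8–H as the only aromatic C–H that a six-membered palladacycle from the C3 oxygen can include. Chemoselectivity against oxidation of the naphthalene by the trivalent-iodine reagent rests on the non-polar, carbonate-buffered medium and on the bulky aryl silyl ether, which also resists transfer to the neighbouring alkoxide.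

Step 7
Reactants: 12 (R)-2-{2-[(tert-butyldimethylsilyl)oxy]ethyl}-7-methoxy-7'-methyl-3'-[(triisopropylsilyl)oxy]spiro[isoindoline-1,2'-naphtho[1,8-bc]furan]-3-one
Product: 14 (S)-3'-hydroxy-2-(2-hydroxyethyl)-7-methoxy-7'-methylspiro[isoindoline-1,2'-naphtho[1,8-bc]furan]-3-one, via mono-silyl phenol 13 (not isolated)
Conditions: Bu4NF/AcOH (1:1, 3 equiv), THF, 0 °C to rt
Reagents that add atoms: none
Why: Fluoride-mediated desilylation removes the aryl silyl ether first and then the primary alkyl one, and the acetic acid buffer keeps the freed naphthol protonated so that the spiro N,O-ketal is not opened and its configuration is carried over unchanged.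

Compound list
1 | 3-methoxybenzoyl chloride | COc1cccc(c1)C(Cl)=O | starting material
2 | 2-[(tert-butyldimethylsilyl)oxy]ethan-1-amine | NCCO[Si](C)(C)C(C)(C)C | starting material
3 | N-{2-[(tert-butyldimethylsilyl)oxy]ethyl}-3-methoxybenzamide | COc1cccc(c1)C(=O)NCCO[Si](C)(C)C(C)(C)C | intermediate
4 | 6-methylnaphthalen-2-ol | Cc1ccc2cc(O)ccc2c1 | starting material
5 | 1-(hydroxymethyl)-6-methylnaphthalen-2-ol (present as its magnesium salt, not isolated) | Cc1ccc2c(CO)c(O)ccc2c1 | intermediate
6 | 2-hydroxy-6-methylnaphthalene-1-carbaldehyde | Cc1ccc2c(C=O)c(O)ccc2c1 | intermediate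
7 | 6-methyl-2-[(triisopropylsilyl)oxy]naphthalene-1-carbaldehyde | Cc1ccc2c(C=O)c(O[Si](C(C)C)(C(C)C)C(C)C)ccc2c1 | intermediate
8 | N,2-dilithio derivative of amide 3 (lithium on nitrogen and on C2 between amide and methoxy, not isolated) | COc1cccc(C(=O)N([Li])CCO[Si](C)(C)C(C)(C)C)c1[Li] | intermediate
9 | (±)-N-{2-[(tert-butyldimethylsilyl)oxy]ethyl}-2-[hydroxy{6-methyl-2-[(triisopropylsilyl)oxy]naphthalen-1-yl}methyl]-3-methoxybenzamide | COc1cccc(C(=O)NCCO[Si](C)(C)C(C)(C)C)c1C(O)c1c(O[Si](C(C)C)(C(C)C)C(C)C)ccc2cc(C)ccc12 | intermediate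
10 | N-{2-[(tert-butyldimethylsilyl)oxy]ethyl}-3-methoxy-2-{6-methyl-2-[(triisopropylsilyl)oxy]-1-naphthoyl}benzamide (keto amide, open tautomer of 11, not isolated) | COc1cccc(C(=O)NCCO[Si](C)(C)C(C)(C)C)c1C(=O)c1c(O[Si](C(C)C)(C(C)C)C(C)C)ccc2cc(C)ccc12 | intermediate
11 | (±)-2-{2-[(tert-butyldimethylsilyl)oxy]ethyl}-3-hydroxy-4-methoxy-3-{6-methyl-2-[(triisopropylsilyl)oxy]naphthalen-1-yl}isoindolin-1-one (racemic, interconverting hemiaminal) | COc1cccc2c1C(O)(c1c(O[Si](C(C)C)(C(C)C)C(C)C)ccc3cc(C)ccc13)N(CCO[Si](C)(C)C(C)(C)C)C2=O | intermediate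
12 | (R)-2-{2-[(tert-butyldimethylsilyl)oxy]ethyl}-7-methoxy-7'-methyl-3'-[(triisopropylsilyl)oxy]spiro[isoindoline-1,2'-naphtho[1,8-bc]furan]-3-one | COc1cccc2c1[C@]1(Oc3cc(C)cc4ccc(O[Si](C(C)C)(C(C)C)C(C)C)c1c34)N(CCO[Si](C)(C)C(C)(C)C)C2=O | intermediate
13 | (S)-2-{2-[(tert-butyldimethylsilyl)oxy]ethyl}-3'-hydroxy-7-methoxy-7'-methylspiro[isoindoline-1,2'-naphtho[1,8-bc]furan]-3-one (not isolated) | COc1cccc2c1[C@]1(Oc3cc(C)cc4ccc(O)c1c34)N(CCO[Si](C)(C)C(C)(C)C)C2=O | intermediate
14 | (S)-3'-hydroxy-2-(2-hydroxyethyl)-7-methoxy-7'-methylspiro[isoindoline-1,2'-naphtho[1,8-bc]furan]-3-one (CNP0434366.2) | COc1cccc2c1[C@]1(Oc3cc(C)cc4ccc(O)c1c34)N(CCO)C2=O | target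

Total step count: 7.
Longest linear sequence: 6 steps (4 → 6 → 7 → 9 → 11 → 12 → 14; steps 2 to 7).

Steps most likely to fail

Step 6 (carries the label "Proposed new method:"). Several processes could defeat it:
- β-aryl elimination from the palladium alkoxide, which would extrude the naphthyl group;
- oxidation of the electron-rich naphthalene by the trivalent-iodine oxidant;
- C–H cleavage at the peri position that is too slow, also because rotation about the C3–naphthyl bond is hindered;
- ring–chain equilibration too slow for the resolution to become dynamic, or too little discrimination between the hemiaminal enantiomers.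

The fallback uses known chemistry, sets out from aldehyde 7 and returns at 12. It installs a halogen at C8 before the fragments are joined, so that the same aryl C–O bond is made by a classical intramolecular O-arylation.
- Carbonyl-directed peri bromination of 7 (Pd(OAc)2 cat., NBS, DCE, 80 °C) should give 8-bromo-6-methyl-2-[(triisopropylsilyl)oxy]naphthalene-1-carbaldehyde F1. The innate 1 > 6 > 8 order of electrophilic substitution in a 2-oxygenated naphthalene points to the same carbon once C1 and C6 are occupied.
- Addition of dilithio amide 8 at −78 °C, where aldehyde addition should outrun lithium–bromine exchange, gives the bromo carbinol F2.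
- Dess–Martin oxidation gives the bromo keto amide F3, which closes to the 8-bromonaphthyl hydroxylactam F4.
- Ullmann-type intramolecular etherification of the hemiaminal hydroxyl (CuI, 1,10-phenanthroline, Cs2CO3, toluene, 110 °C) gives the racemic bis-silyl spiro ketal F5.
- Preparative HPLC on a chiral stationary phase delivers 12.

Step 4. The doubly flanked aryllithium may add only slowly to the doubly flanked aldehyde, giving time for silyl transfer from the naphthol oxygen to the new alkoxide, and the hydroxy amide may lactonise with loss of the amine arm on work-up.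

The fallback sets out from dilithio amide 8 and naphthol 4 and returns at 11. It forms the congested C–C bond by electrophilic substitution at the intrinsically nucleophilic C1 of the free naphthol instead of by organolithium addition.
- Quenching 8 with DMF gives the 2-formylbenzamide F6, which closes on work-up to 2-{2-[(tert-butyldimethylsilyl)oxy]ethyl}-3-hydroxy-4-methoxyisoindolin-1-one F7.
- Brønsted-acid-catalysed amidoalkylation of 4 (N-acyliminium aza-Friedel–Crafts reaction; cat. (PhO)2PO2H, CH2Cl2, rt) gives the 3-(2-hydroxy-6-methylnaphthalen-1-yl)isoindolinone F8.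
- TIPSCl/imidazole gives its triisopropylsilyl ether F9.
- Deprotonation at C3 (KN(SiMe3)2, THF, −78 °C) and oxygen transfer from 2-(phenylsulfonyl)-3-phenyloxaziridine (Davis hydroxylation of a stabilised carbanion) gives 11.

Step 5. Oxidation of the crowded diaryl carbinol may be slow, and acid-promoted lactonisation of the hydroxy amide with expulsion of the amine arm can then compete.

The fallback sets out from aldehyde 7 and returns at 11. It reaches the ketone oxidation state without passing through the carbinol, and is reasonable if step 4 has shown that 8 adds to this naphthalene carbonyl.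
- Pinnick oxidation of 7 (NaClO2, NaH2PO4, 2-methyl-2-butene, t-BuOH/H2O) gives 6-methyl-2-[(triisopropylsilyl)oxy]naphthalene-1-carboxylic acid F10.
- (COCl)2 with cat. DMF in CH2Cl2 gives 6-methyl-2-[(triisopropylsilyl)oxy]naphthalene-1-carbonyl chloride F11.
- Acylation of dilithio amide 8 with this chloride at −78 °C gives keto amide 10, which closes to 11 on work-up.

Further compounds
F1 | step 6 | 8-bromo-6-methyl-2-[(triisopropylsilyl)oxy]naphthalene-1-carbaldehyde | Cc1cc(Br)c2c(C=O)c(O[Si](C(C)C)(C(C)C)C(C)C)ccc2c1
F2 | step 6 | (±)-2-[{8-bromo-6-methyl-2-[(triisopropylsilyl)oxy]naphthalen-1-yl}(hydroxy)methyl]-N-{2-[(tert-butyldimethylsilyl)oxy]ethyl}-3-methoxybenzamide | COc1cccc(C(=O)NCCO[Si](C)(C)C(C)(C)C)c1C(O)c1c(O[Si](C(C)C)(C(C)C)C(C)C)ccc2cc(C)cc(Br)c12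
F3 | step 6 | 2-{8-bromo-6-methyl-2-[(triisopropylsilyl)oxy]-1-naphthoyl}-N-{2-[(tert-butyldimethylsilyl)oxy]ethyl}-3-methoxybenzamide | COc1cccc(C(=O)NCCO[Si](C)(C)C(C)(C)C)c1C(=O)c1c(O[Si](C(C)C)(C(C)C)C(C)C)ccc2cc(C)cc(Br)c12
F4 | step 6 | (±)-3-{8-bromo-6-methyl-2-[(triisopropylsilyl)oxy]naphthalen-1-yl}-2-{2-[(tert-butyldimethylsilyl)oxy]ethyl}-3-hydroxy-4-methoxyisoindolin-1-one | COc1cccc2c1C(O)(c1c(O[Si](C(C)C)(C(C)C)C(C)C)ccc3cc(C)cc(Br)c13)N(CCO[Si](C)(C)C(C)(C)C)C2=O
F5 | step 6 | racemic 2-{2-[(tert-butyldimethylsilyl)oxy]ethyl}-7-methoxy-7'-methyl-3'-[(triisopropylsilyl)oxy]spiro[isoindoline-1,2'-naphtho[1,8-bc]furan]-3-one | COc1cccc2c1C1(Oc3cc(C)cc4ccc(O[Si](C(C)C)(C(C)C)C(C)C)c1c34)N(CCO[Si](C)(C)C(C)(C)C)C2=O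
F6 | step 4 | N-{2-[(tert-butyldimethylsilyl)oxy]ethyl}-2-formyl-3-methoxybenzamide | COc1cccc(C(=O)NCCO[Si](C)(C)C(C)(C)C)c1C=O
F7 | step 4 | (±)-2-{2-[(tert-butyldimethylsilyl)oxy]ethyl}-3-hydroxy-4-methoxyisoindolin-1-one | COc1cccc2c1C(O)N(CCO[Si](C)(C)C(C)(C)C)C2=O
F8 | step 4 | (±)-2-{2-[(tert-butyldimethylsilyl)oxy]ethyl}-3-(2-hydroxy-6-methylnaphthalen-1-yl)-4-methoxyisoindolin-1-one | COc1cccc2c1C(c1c(O)ccc3cc(C)ccc13)N(CCO[Si](C)(C)C(C)(C)C)C2=O
F9 | step 4 | (±)-2-{2-[(tert-butyldimethylsilyl)oxy]ethyl}-4-methoxy-3-{6-methyl-2-[(triisopropylsilyl)oxy]naphthalen-1-yl}isoindolin-1-one | COc1cccc2c1C(c1c(O[Si](C(C)C)(C(C)C)C(C)C)ccc3cc(C)ccc13)N(CCO[Si](C)(C)C(C)(C)C)C2=O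
F10 | step 5 | 6-methyl-2-[(triisopropylsilyl)oxy]naphthalene-1-carboxylic acid | Cc1ccc2c(C(O)=O)c(O[Si](C(C)C)(C(C)C)C(C)C)ccc2c1
F11 | step 5 | 6-methyl-2-[(triisopropylsilyl)oxy]naphthalene-1-carbonyl chloride | Cc1ccc2c(C(Cl)=O)c(O[Si](C(C)C)(C(C)C)C(C)C)ccc2c1
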